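**Plan**
- Retrosynthesis: the C3–O(acyl) bond of the veratrate ester is cut first (with inversion at C3). Then, in one operation, the O1–C5 bond of the lactone and the bond between the exocyclic CH2 and the phenyl ipso carbon are cut.
- Enabling feature: C5 of the γ-lactone ring (O1–C2(=O)–C3–C4–C5) carries both the ring oxygen O1 and a CH2–phenyl arm. O1 and the phenyl ring therefore sit on the two carbons of a former terminal C=C of a pent-4-enoic acid.
- Forward: L-allylglycine is deaminated to the (S)-2-hydroxy acid and the hydroxyl is silylated. A gold-catalysed oxyarylation with phenylboronic acid then closes the only ring (the γ-lactone) and attaches the phenyl group. Desilylation and esterification with veratric acid finish the molecule.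
- Stereochemistry: C3 comes from L-allylglycine (S, kept by double inversion). C5 (R) is induced by C3 in the cis-selective ring closure. The Mitsunobu esterification inverts C3 to R and gives the trans (3R,5R) target.
- The hydroxyl is masked as a TBS ether for the key step, because a free α-hydroxy acid would be bound by phenylboronic acid as a cyclic boronate.

Key step: step 3

Remark: the lactone is numbered O1, C2 (carbonyl), C3, C4, C5 throughout; L-allylglycine, phenylboronic acid and 3,4-dimethoxybenzoic acid are assumed to be commercial; TBS = tert-butyldimethylsilyl.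

**Step 1**
Reactants: 1 L-allylglycine [(S)-2-aminopent-4-enoic acid]
Product: 4 (S)-2-hydroxypent-4-enoic acid, via diazonium carboxylate 2 (not isolated), via α-lactone 3 (not isolated)
Conditions: NaNO2, 1 M aq. H2SO4, 0 °C → rt
Reagents that add atoms: water, O
Why: Diazotisation of the α-amino acid (deaminative hydroxylation) gives diazonium 2, which the neighbouring carboxylate displaces to α-lactone 3 before water reopens it at the same carbon, so two SN2 inversions leave C2 as (S), i.e. net retention.

**Step 2**
Reactants: 4 (S)-2-hydroxypent-4-enoic acid
Product: 6 (S)-2-((tert-butyldimethylsilyl)oxy)pent-4-enoic acid, via bis-silyl derivative 5 (not isolated)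
Conditions: TBSCl, imidazole, DMF, rt; then K2CO3, MeOH/THF/H2O, rt; aq. citric acid to pH 4
Reagents that add atoms: tert-butyldimethylsilyl chloride, CC(C)(C)[Si](C)(C)Cl
Why: Silylation with TBSCl/imidazole covers both OH and CO2H, and the silyl ester of 5, far more labile than the silyl ether, is then hydrolysed selectively by carbonate, a standard one-pot silyl protection of α-hydroxy acids that breaks no bond at C2 and removes the free hydroxyl that would otherwise bind the boronic acid in step 3.

**Step 3**
Reactants: 6 (S)-2-((tert-butyldimethylsilyl)oxy)pent-4-enoic acid; 7 phenylboronic acid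
Product: 9 (3S,5R)-5-benzyl-3-((tert-butyldimethylsilyl)oxy)dihydrofuran-2(3H)-one, via alkylgold(III) fluoride 8 (not isolated)
Conditions: Ph3PAuCl (5 mol%), Selectfluor (2 equiv), PhB(OH)2 (2 equiv), MeCN, 60 °C
Reagents that add atoms: phenylboronic acid (7), OB(O)c1ccccc1
Why: Selectfluor oxidises Ph3PAuCl to a cationic gold(III) fluoride that binds the terminal alkene of 6; the carboxyl oxygen then adds anti to the internal alkene carbon to give the alkylgold(III) fluoride 8, and phenylboronic acid, drawn to gold by the B–F interaction, transfers its phenyl group so that C(sp3)–C(sp2) reductive elimination forms the CH2–Ph bond and returns gold(I). The closest known reaction type is the gold-catalysed oxidative oxyarylation (carbolactonisation) of pent-4-enoic acids with arylboronic acids and an electrophilic fluorine oxidant. The γ-lactone closes in the 5-exo-trig mode through the O1–C5 bond. The new stereocentre C5 is controlled by the existing C3 centre: in the envelope-like arrangement of the oxyauration, which is expected to be reversible, the silyloxy group and the CH2–Au arm both prefer pseudo-equatorial positions, and this leads to the 3,5-cis (3S,5R) lactone. The step needs exo regioselectivity (oxygen to the internal and phenyl to the terminal carbon) and 3,5-cis diastereoselectivity; the unhindered monosubstituted alkene and the five-membered ring size secure the first, the bulky C3 silyloxy group is relied on for the second, and any trans isomer should be removed by chromatography at this stage. The silyl ether keeps the hydroxyl away from boron and from the oxidant, and its loss after ring closure would only deliver 10 one step early.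

**Step 4**
Reactants: 9 (3S,5R)-5-benzyl-3-((tert-butyldimethylsilyl)oxy)dihydrofuran-2(3H)-one
Product: 10 (3S,5R)-5-benzyl-3-hydroxydihydrofuran-2(3H)-one
Conditions: HF·pyridine, THF, 0 °C → rt
Reagents that add atoms: none
Why: Fluoride-mediated desilylation driven by the strong Si–F bond, run under mildly acidic HF·pyridine so that the lactone is not opened and C3 is not epimerised by base, while no bond to C3 or C5 is broken.

**Step 5**
Reactants: 10 (3S,5R)-5-benzyl-3-hydroxydihydrofuran-2(3H)-one; 11 3,4-dimethoxybenzoic acid (veratric acid)
Product: 13 Trichoderolide F [(3R,5R)-5-benzyl-2-oxotetrahydrofuran-3-yl 3,4-dimethoxybenzoate], via alkoxyphosphonium veratrate 12 (not isolated)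
Conditions: PPh3, DIAD, THF, 0 °C → rt
Reagents that add atoms: 3,4-dimethoxybenzoic acid (11), COc1ccc(C(=O)O)cc1OC
Why: Mitsunobu esterification: the hydroxyl is activated as alkoxyphosphonium salt 12 and displaced by veratrate in an SN2 reaction at the carbonyl-activated C3, which inverts this centre from S to R and turns the cis alcohol into the trans (3R,5R) ester while C5 is untouched.

**Compound list**
1 | L-allylglycine, (S)-2-aminopent-4-enoic acid | N[C@@H](CC=C)C(=O)O | starting material
2 | (S)-1-carboxylatobut-3-ene-1-diazonium (diazonium carboxylate zwitterion) | N#[N+][C@@H](CC=C)C(=O)[O-] | intermediate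
3 | (R)-3-allyloxiran-2-one (α-lactone) | O=C1O[C@@H]1CC=C | intermediate
4 | (S)-2-hydroxypent-4-enoic acid | O[C@@H](CC=C)C(=O)O | intermediate
5 | tert-butyldimethylsilyl (S)-2-((tert-butyldimethylsilyl)oxy)pent-4-enoate | CC(C)(C)[Si](C)(C)O[C@@H](CC=C)C(=O)O[Si](C)(C)C(C)(C)C | intermediate
6 | (S)-2-((tert-butyldimethylsilyl)oxy)pent-4-enoic acid | CC(C)(C)[Si](C)(C)O[C@@H](CC=C)C(=O)O | intermediate
7 | phenylboronic acid | OB(O)c1ccccc1 | starting material
8 | alkylgold(III) fluoride: the 3,5-cis lactone of 9 with Au(F)(Cl)(PPh3) on the exocyclic CH2 in place of phenyl | CC(C)(C)[Si](C)(C)O[C@H]1C[C@@H](C[Au-](F)(Cl)[P+](c2ccccc2)(c2ccccc2)c2ccccc2)OC1=O | intermediate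
9 | (3S,5R)-5-benzyl-3-((tert-butyldimethylsilyl)oxy)dihydrofuran-2(3H)-one (3,5-cis) | CC(C)(C)[Si](C)(C)O[C@H]1C[C@@H](Cc2ccccc2)OC1=O | intermediate
10 | (3S,5R)-5-benzyl-3-hydroxydihydrofuran-2(3H)-one (3,5-cis) | O[C@H]1C[C@@H](Cc2ccccc2)OC1=O | intermediate
11 | 3,4-dimethoxybenzoic acid (veratric acid) | COc1ccc(C(=O)O)cc1OC | starting material
12 | [(3S,5R)-5-benzyl-2-oxotetrahydrofuran-3-yl]oxy(triphenyl)phosphonium 3,4-dimethoxybenzoate | [O-]C(=O)c1ccc(OC)c(OC)c1.c1ccc(cc1)[P+](c1ccccc1)(c1ccccc1)O[C@H]1C[C@@H](Cc2ccccc2)OC1=O | intermediate
13 | Trichoderolide F, (3R,5R)-5-benzyl-2-oxotetrahydrofuran-3-yl 3,4-dimethoxybenzoate (3,5-trans) | COc1ccc(C(=O)O[C@@H]2C[C@@H](Cc3ccccc3)OC2=O)cc1OC | target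

Total step count: 5
Longest linear sequence: 5 steps (1 → 4 → 6 → 9 → 10 → 13)

**Steps most likely to fail**

Step 3. The oxyauration may show too little 3,5-cis facial selectivity. The boronic acid may be consumed by homocoupling or protodeboronation. The silyl ether may also be lost in the acidic, fluoride-containing medium before the ring has closed. The fallback separates the two bond formations and uses classical chemistry. It sets out from 6: iodolactonisation under equilibrating conditions (I2, MeCN, 0 °C → rt), which favour the cis lactone of 2-substituted pent-4-enoic acids, should give (3S,5S)-3-((tert-butyldimethylsilyl)oxy)-5-(iodomethyl)dihydrofuran-2(3H)-one F1. This has the same spatial arrangement as 9; the C5 descriptor changes only through the priority of iodine. Displacement of the primary iodide with lithium diphenylcuprate (from PhLi and CuI, THF/Et2O, −40 °C) then forms the CH2–phenyl bond, and the route is rejoined at 9.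

Step 5. The activated alkoxyphosphonium may eliminate towards the butenolide. Part of the ester may form with retention through an acyloxyphosphonium pathway. Removal of the phosphine oxide and hydrazide residues may also cost material. The fallback sets out from 10: triflation (Tf2O, pyridine, CH2Cl2, −20 °C) gives (3S,5R)-5-benzyl-2-oxotetrahydrofuran-3-yl trifluoromethanesulfonate F2. Caesium 3,4-dimethoxybenzoate (from 11 and Cs2CO3) in DMF at 0 °C → rt then displaces the α-carbonyl triflate by SN2 with inversion, and the route is rejoined at 13.

Step 1. Water may intercept the diazonium directly, which would erode configurational purity. Nitrosating species may attack the alkene. Recovery of the small, water-soluble hydroxy acid from the aqueous phase may be poor. The fallback replaces the first step, so it does not set out from a numbered compound but from commercial methyl (S)-glycidate F3. Copper-catalysed opening at the CH2 terminus with vinylmagnesium bromide (CuI cat., THF, −78 → −30 °C) leaves the stereocentre untouched and gives methyl (S)-2-hydroxypent-4-enoate F4. Silylation (TBSCl, imidazole, DMF) gives methyl (S)-2-((tert-butyldimethylsilyl)oxy)pent-4-enoate F5. Saponification (LiOH, THF/H2O, 0 °C) rejoins the route at 6, so the free hydroxy acid 4 is never isolated.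

**Further compounds**
F1 | step 3 | (3S,5S)-3-((tert-butyldimethylsilyl)oxy)-5-(iodomethyl)dihydrofuran-2(3H)-one | CC(C)(C)[Si](C)(C)O[C@H]1C[C@@H](CI)OC1=O
F2 | step 5 | (3S,5R)-5-benzyl-2-oxotetrahydrofuran-3-yl trifluoromethanesulfonate | FC(F)(F)S(=O)(=O)O[C@H]1C[C@@H](Cc2ccccc2)OC1=O
F3 | step 1 | methyl (S)-oxirane-2-carboxylate (methyl (S)-glycidate, purchased) | COC(=O)[C@@H]1CO1
F4 | step 1 | methyl (S)-2-hydroxypent-4-enoate | O[C@@H](CC=C)C(=O)OC
F5 | step 1 | methyl (S)-2-((tert-butyldimethylsilyl)oxy)pent-4-enoate | CC(C)(C)[Si](C)(C)O[C@@H](CC=C)C(=O)OC
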